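**Retrosynthetic overview**
- The strategy rests on the 1-methylimidazolidine-2,5-dione ring, joined through its amidine carbon C4 to the exocyclic nitrogen on C2 of the imidazole. In that ring C4–C5 is an oxalic amidine unit and N1(Me)–C2(=O)–N3 is an N-methylurea unit.
- This ring is disconnected last, at N3–C2 and N1–C5, into an imidazol-2-yl oxalamidine ethyl ester and a methyl isocyanate equivalent (N-succinimidyl N-methylcarbamate).
- The oxalamidine ester comes from the 2-aminoimidazole and ethyl 2-ethoxy-2-iminoacetate. The 2-amino group comes from C2 lithiation, azide transfer and hydrogenation, which also frees the phenol.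
- The two benzyl groups are placed on bought 4,5-diiodo-1-methylimidazole: C5 first (iodine–magnesium exchange, aldehyde addition, ionic hydrogenation), then C4 (Negishi coupling).
- Ring order: the imidazole is bought intact; the imidazolidinedione is the only ring made and is closed in the last step.

Key step: step 8

Assumption: 4,5-diiodo-1-methyl-1H-imidazole, 4-methoxybenzylzinc chloride (THF solution), ethyl 2-ethoxy-2-iminoacetate and N-succinimidyl N-methylcarbamate are taken as purchasable. The oxalamidine ester, its methylurea and the target are each drawn as one of their interconverting amidine tautomers. The target has no stereocentre.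

**Step 1**
Reactants: 1 2-hydroxy-3,4-dimethoxybenzaldehyde
Product: 2 2-(benzyloxy)-3,4-dimethoxybenzaldehyde
Conditions: BnBr, K2CO3, DMF, 60 °C
Reagents that add atoms: benzyl bromide, BrCc1ccccc1
Why: Williamson O-alkylation of the phenoxide; the benzyl ether masks the acidic OH through the organometallic steps and is later removed by the same hydrogenation that reduces the azide.

**Step 2**
Reactants: 3 4,5-diiodo-1-methyl-1H-imidazole; 4 ethylmagnesium bromide; 2 2-(benzyloxy)-3,4-dimethoxybenzaldehyde
Product: 6 [2-(benzyloxy)-3,4-dimethoxyphenyl](4-iodo-1-methyl-1H-imidazol-5-yl)methanol (racemic), via imidazol-5-ylmagnesium bromide 5 (not isolated)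
Conditions: EtMgBr, THF, rt; then 2, THF, rt; aq NH4Cl
Reagents that add atoms: none
Why: Iodine–magnesium exchange of the diiodide should take place selectively at C5, next to N-methyl, and the Grignard reagent then adds to the aldehyde (Grignard 1,2-addition); the carbinol centre forms racemic and is removed in step 3.

**Step 3**
Reactants: 6 [2-(benzyloxy)-3,4-dimethoxyphenyl](4-iodo-1-methyl-1H-imidazol-5-yl)methanol
Product: 7 5-[2-(benzyloxy)-3,4-dimethoxybenzyl]-4-iodo-1-methyl-1H-imidazole
Conditions: Et3SiH, TFA, CH2Cl2, 0 °C to rt; aq NaHCO3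
Reagents that add atoms: none
Why: Ionic hydrogenation: TFA ionises the carbinol to a benzylic cation stabilised by the para-methoxy and ortho-benzyloxy groups, and Et3SiH delivers hydride; the C–I bond and the aryl benzyl ether should tolerate these conditions at or below room temperature.

**Step 4**
Reactants: 7 5-[2-(benzyloxy)-3,4-dimethoxybenzyl]-4-iodo-1-methyl-1H-imidazole; 8 4-methoxybenzylzinc chloride
Product: 9 5-[2-(benzyloxy)-3,4-dimethoxybenzyl]-4-(4-methoxybenzyl)-1-methyl-1H-imidazole
Conditions: Pd(OAc)2 (2 mol%), SPhos (4 mol%), THF, rt to 50 °C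
Reagents that add atoms: none
Why: Negishi cross-coupling: zerovalent palladium formed in the flask inserts into the C4–I bond, the benzylic zinc reagent transmetalates and reductive elimination forms the C4–CH2 bond; the benzyl group has no β-hydrogen to eliminate.

**Step 5**
Reactants: 9 5-[2-(benzyloxy)-3,4-dimethoxybenzyl]-4-(4-methoxybenzyl)-1-methyl-1H-imidazole; 10 n-butyllithium
Product: 12 2-azido-5-[2-(benzyloxy)-3,4-dimethoxybenzyl]-4-(4-methoxybenzyl)-1-methyl-1H-imidazole, via 2-lithioimidazole 11 (not isolated)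
Conditions: n-BuLi, THF, −78 °C; TsN3, −78 °C to rt; H2O
Reagents that add atoms: tosyl azide (4-methylbenzenesulfonyl azide), Cc1ccc(cc1)S(=O)(=O)N=[N+]=[N-]
Why: The C2–H between the two ring nitrogens is the kinetically most acidic C–H and is lithiated at −78 °C (azole C2 lithiation); the aryllithium adds to the terminal nitrogen of tosyl azide and the triazenyl anion expels sulfinate (azide transfer).

**Step 6**
Reactants: 12 2-azido-5-[2-(benzyloxy)-3,4-dimethoxybenzyl]-4-(4-methoxybenzyl)-1-methyl-1H-imidazole
Product: 13 2-amino-5-(2-hydroxy-3,4-dimethoxybenzyl)-4-(4-methoxybenzyl)-1-methyl-1H-imidazole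
Conditions: H2 (1 atm), 10% Pd/C, EtOH, rt; used directly under inert gas
Reagents that add atoms: none
Why: Catalytic hydrogenation reduces the azide to the primary amine with loss of dinitrogen and hydrogenolyses the aryl benzyl ether in the same operation; the imidazolyl–CH2–aryl bonds are not cleaved.

**Step 7**
Reactants: 13 2-amino-5-(2-hydroxy-3,4-dimethoxybenzyl)-4-(4-methoxybenzyl)-1-methyl-1H-imidazole; 14 ethyl 2-ethoxy-2-iminoacetate
Product: 15 ethyl 2-{[5-(2-hydroxy-3,4-dimethoxybenzyl)-4-(4-methoxybenzyl)-1-methyl-1H-imidazol-2-yl]amino}-2-iminoacetate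
Conditions: 14 (1.5 equiv), AcOH (0.2 equiv), EtOH, rt to 40 °C
Reagents that add atoms: none
Why: Pinner-type amidine synthesis: the exocyclic amino group adds to the imidate carbon, which is more electrophilic toward amines than the ester, and ethanol is expelled; addition through ring N3 is reversible because only the exocyclic adduct can lose ethanol to a neutral conjugated amidine.

**Step 8**
Reactants: 15 ethyl 2-{[5-(2-hydroxy-3,4-dimethoxybenzyl)-4-(4-methoxybenzyl)-1-methyl-1H-imidazol-2-yl]amino}-2-iminoacetate; 16 N-succinimidyl N-methylcarbamate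
Product: 18 pyronaamidine, via N-methylurea 17 (not isolated)
Conditions: 16 (1.1 equiv), i-Pr2NEt, MeCN, 0 °C to rt; then DBU (0.2 equiv), 40 °C
Reagents that add atoms: none
Why: The terminal amidine nitrogen of 15, which carries the NH2 in the conjugated tautomer imidazolyl–N=C(NH2)–CO2Et, attacks the carbamoyl donor (directly or through methyl isocyanate released by base) and gives the methylurea 17. The urea N–H(Me) then attacks the adjacent, strongly electrophilic α-imino ester carbonyl and expels ethanol in a 5-exo-trig acyl substitution, closing the imidazolidine-2,5-dione ring with N-methyl between the two carbonyls (bonds N3–C2 and N1–C5). The closest known chemistry is the hydantoin synthesis from α-amino esters with isocyanates or succinimidyl carbamates and the corresponding carbamoylation–cyclisation of amidino esters. No stereocentre is formed. The step needs site selectivity for the terminal nitrogen over the internal amidine nitrogen, imidazole N3 and the phenol: the internal nitrogen is flanked by the imidazole ring and the amidine carbon and would give a crowded urea that should revert, N3-carbamoyl and aryl carbamate adducts give the isocyanate back under the basic conditions, and the terminal adduct is held by an N–H···O=C hydrogen bond before it closes irreversibly. A small excess of 16 limits carbamoylation of the product.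

**Compound list**
1 | 2-hydroxy-3,4-dimethoxybenzaldehyde | COc1ccc(C=O)c(O)c1OC | starting material
2 | 2-(benzyloxy)-3,4-dimethoxybenzaldehyde | COc1ccc(C=O)c(OCc2ccccc2)c1OC | intermediate
3 | 4,5-diiodo-1-methyl-1H-imidazole | Cn1cnc(I)c1I | starting material
4 | ethylmagnesium bromide | CC[Mg]Br | starting material
5 | (4-iodo-1-methyl-1H-imidazol-5-yl)magnesium bromide | Cn1cnc(I)c1[Mg]Br | intermediate
6 | [2-(benzyloxy)-3,4-dimethoxyphenyl](4-iodo-1-methyl-1H-imidazol-5-yl)methanol (racemic) | COc1ccc(C(O)c2c(I)ncn2C)c(OCc2ccccc2)c1OC | intermediate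
7 | 5-[2-(benzyloxy)-3,4-dimethoxybenzyl]-4-iodo-1-methyl-1H-imidazole | COc1ccc(Cc2c(I)ncn2C)c(OCc2ccccc2)c1OC | intermediate
8 | 4-methoxybenzylzinc chloride | COc1ccc(C[Zn]Cl)cc1 | starting material
9 | 5-[2-(benzyloxy)-3,4-dimethoxybenzyl]-4-(4-methoxybenzyl)-1-methyl-1H-imidazole | COc1ccc(Cc2ncn(C)c2Cc2ccc(OC)c(OC)c2OCc2ccccc2)cc1 | intermediate
10 | n-butyllithium | [Li]CCCC | starting material
11 | {5-[2-(benzyloxy)-3,4-dimethoxybenzyl]-4-(4-methoxybenzyl)-1-methyl-1H-imidazol-2-yl}lithium | COc1ccc(Cc2nc([Li])n(C)c2Cc2ccc(OC)c(OC)c2OCc2ccccc2)cc1 | intermediate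
12 | 2-azido-5-[2-(benzyloxy)-3,4-dimethoxybenzyl]-4-(4-methoxybenzyl)-1-methyl-1H-imidazole | COc1ccc(Cc2nc(N=[N+]=[N-])n(C)c2Cc2ccc(OC)c(OC)c2OCc2ccccc2)cc1 | intermediate
13 | 2-amino-5-(2-hydroxy-3,4-dimethoxybenzyl)-4-(4-methoxybenzyl)-1-methyl-1H-imidazole | COc1ccc(Cc2nc(N)n(C)c2Cc2ccc(OC)c(OC)c2O)cc1 | intermediate
14 | ethyl 2-ethoxy-2-iminoacetate | CCOC(=N)C(=O)OCC | starting material
15 | ethyl 2-{[5-(2-hydroxy-3,4-dimethoxybenzyl)-4-(4-methoxybenzyl)-1-methyl-1H-imidazol-2-yl]amino}-2-iminoacetate | CCOC(=O)C(=N)Nc1nc(Cc2ccc(OC)cc2)c(Cc2ccc(OC)c(OC)c2O)n1C | intermediate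
16 | N-succinimidyl N-methylcarbamate | CNC(=O)ON1C(=O)CCC1=O | starting material
17 | ethyl 2-{[5-(2-hydroxy-3,4-dimethoxybenzyl)-4-(4-methoxybenzyl)-1-methyl-1H-imidazol-2-yl]amino}-2-[(methylcarbamoyl)imino]acetate | CCOC(=O)C(=NC(=O)NC)Nc1nc(Cc2ccc(OC)cc2)c(Cc2ccc(OC)c(OC)c2O)n1C | intermediate
18 | pyronaamidine | COc1ccc(Cc2nc(NC3=NC(=O)N(C)C3=O)n(C)c2Cc2ccc(OC)c(OC)c2O)cc1 | target

**Total step count:** 8
**Longest linear sequence:** 8 steps (from 1 through steps 1 to 8)

**Steps most likely to fail**

Step 8. Carbamoylation may go to the internal amidine nitrogen, imidazole N3 or the phenol, and the ester may close onto imidazole N3 instead of the urea nitrogen, so that isomeric ring systems form. The fallback sets out from 13 and comes back to the route at 18, using the preformed ring. 1-Methylimidazolidine-2,4,5-trione is O-silylated with N,O-bis(trimethylsilyl)acetamide in MeCN to 1-methyl-4-[(trimethylsilyl)oxy]-1H-imidazole-2,5-dione F1. The amino group of 13 adds to C4 of F1 at reflux and trimethylsilanol is lost, which should give 18 directly with no ring closure to control.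

Step 7. The weakly nucleophilic amino group may react slowly, the amine may attack the ester carbonyl instead of the imidate carbon, or the new ester may cyclise onto ring N3. The fallback sets out from 12 and comes back at 15; it fixes the exocyclic N–C bond through the azide nitrogen. Staudinger reaction of 12 with PPh3 in THF gives the iminophosphorane 5-[2-(benzyloxy)-3,4-dimethoxybenzyl]-4-(4-methoxybenzyl)-1-methyl-N-(triphenylphosphoranylidene)-1H-imidazol-2-amine F2. Ethyl chlorooxoacetate converts it, with loss of triphenylphosphine oxide, into the imidoyl chloride ethyl 2-chloro-2-({5-[2-(benzyloxy)-3,4-dimethoxybenzyl]-4-(4-methoxybenzyl)-1-methyl-1H-imidazol-2-yl}imino)acetate F3. Ammonia in THF at −40 °C displaces chloride to give the O-benzyl oxalamidine ethyl 2-({5-[2-(benzyloxy)-3,4-dimethoxybenzyl]-4-(4-methoxybenzyl)-1-methyl-1H-imidazol-2-yl}amino)-2-iminoacetate F4. Hydrogenolysis (H2, Pd/C, EtOH) then frees the phenol and gives 15.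

Step 4. Oxidative addition into the crowded, electron-rich C4–I bond may be slow, N3 may bind the catalyst, and the benzylzinc reagent may homocouple or the iodide may be protodehalogenated. The fallback sets out from 7 and comes back at 9 by polar chemistry. Iodine–magnesium exchange of 7 with EtMgBr (4) in THF gives {5-[2-(benzyloxy)-3,4-dimethoxybenzyl]-1-methyl-1H-imidazol-4-yl}magnesium bromide F5. Addition to 4-methoxybenzaldehyde gives racemic {5-[2-(benzyloxy)-3,4-dimethoxybenzyl]-1-methyl-1H-imidazol-4-yl}(4-methoxyphenyl)methanol F6. Ionic hydrogenation (Et3SiH, TFA, CH2Cl2) then gives 9.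

**Further compounds**
F1 | step 8 | 1-methyl-4-[(trimethylsilyl)oxy]-1H-imidazole-2,5-dione | CN1C(=O)N=C(O[Si](C)(C)C)C1=O
F2 | step 7 | 5-[2-(benzyloxy)-3,4-dimethoxybenzyl]-4-(4-methoxybenzyl)-1-methyl-N-(triphenylphosphoranylidene)-1H-imidazol-2-amine | COc1ccc(Cc2nc(N=P(c3ccccc3)(c3ccccc3)c3ccccc3)n(C)c2Cc2ccc(OC)c(OC)c2OCc2ccccc2)cc1
F3 | step 7 | ethyl 2-chloro-2-({5-[2-(benzyloxy)-3,4-dimethoxybenzyl]-4-(4-methoxybenzyl)-1-methyl-1H-imidazol-2-yl}imino)acetate | CCOC(=O)C(Cl)=Nc1nc(Cc2ccc(OC)cc2)c(Cc2ccc(OC)c(OC)c2OCc2ccccc2)n1C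
F4 | step 7 | ethyl 2-({5-[2-(benzyloxy)-3,4-dimethoxybenzyl]-4-(4-methoxybenzyl)-1-methyl-1H-imidazol-2-yl}amino)-2-iminoacetate | CCOC(=O)C(=N)Nc1nc(Cc2ccc(OC)cc2)c(Cc2ccc(OC)c(OC)c2OCc2ccccc2)n1C
F5 | step 4 | {5-[2-(benzyloxy)-3,4-dimethoxybenzyl]-1-methyl-1H-imidazol-4-yl}magnesium bromide | COc1ccc(Cc2c([Mg]Br)ncn2C)c(OCc2ccccc2)c1OC
F6 | step 4 | {5-[2-(benzyloxy)-3,4-dimethoxybenzyl]-1-methyl-1H-imidazol-4-yl}(4-methoxyphenyl)methanol (racemic) | COc1ccc(C(O)c2ncn(C)c2Cc2ccc(OC)c(OC)c2OCc2ccccc2)cc1
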